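**Retrosynthetic overview**
1. Target acid ⇒ its 2-(trimethylsilyl)ethyl (TMSE) ester, cleaved last with fluoride so that the triene and the β-keto-acid-like core are spared.
2. The cyclohexadienone, the only ring and formed last, ⇒ an open-chain 3,5,7-triketo ester by intramolecular Knoevenagel aldol condensation. This closes the C(CO2R)=C(CH3) bond.
3. Triketo ester ⇒ γ-acylation of a 3-oxopentanoate dianion by an α-quaternary β-keto acid.
4. The quaternary C–CH2(farnesyl) bond and the 2'E alkene ⇒ [3,3] dianionic Carroll rearrangement of (S)-nerolidyl 2-methylacetoacetate. The carbinol centre of nerolidol is traded for the ring stereocentre.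
5. That ester ⇒ natural (+)-(3S,6E)-nerolidol plus ethyl 2-methylacetoacetate, joined by O-acylation with the carbinol C–O bond untouched.

Assumption: natural (+)-(3S,6E)-nerolidol (cabreuva-oil grade, high ee, 6E) is bought as such, and the target is the (R) enantiomer in the tautomer drawn in the SMILES.

**Step 1**
Reactants: 1 (+)-(3S,6E)-nerolidol; 2 ethyl 2-methyl-3-oxobutanoate (racemic, labile α-centre)
Product: 3 (3S,6E)-3,7,11-trimethyldodeca-1,6,10-trien-3-yl 2-methyl-3-oxobutanoate (about 1:1 at the labile α-carbon, of no consequence)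
Conditions: 2 (3 equiv), DMAP (0.3 equiv), toluene, reflux, 4 Å MS in a Soxhlet (EtOH removal), 36 h; excess 2 distilled off in vacuo
Reagents that add atoms: none
Why: DMAP-catalysed β-keto ester transesterification runs through an acylketene that even a tertiary alcohol traps at oxygen, so the C3–O bond and the S configuration of nerolidol are not touched, and 110 °C is below the onset of the thermal Carroll reaction.

**Step 2**
Reactants: 3 (3S,6E)-nerolidyl 2-methyl-3-oxobutanoate
Product: 5 (2R,4E,8E)-2-acetyl-2,5,9,13-tetramethyltetradeca-4,8,12-trienoic acid, via Li-chelated dilithium dienediolate of 3 4 (not isolated)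
Conditions: LDA (2.3 equiv), THF, −78 °C, 1 h; then 20 °C, 12 h; ice-cold 1 M HCl to pH 3, Et2O, 0 °C; crude acid kept at ≤5 °C and used the same day
Reagents that add atoms: lithium diisopropylamide (LDA), CC(C)[N-]C(C)C.[Li+] (supplies only the Li of 4; no atom of it is in 5)
Why: In this dianionic (ester-enolate) Carroll rearrangement, a [3,3]-sigmatropic shift, chelation locks the C(OLi)=CH2 group of 4 cis to the ester OLi, and a chair transition state with the homogeranyl chain equatorial and the carbinol methyl axial delivers C1' suprafacially to one enolate face, so the 3S carbinol centre is exchanged for the 2R quaternary centre and the 4E alkene (the minor 4Z isomer, from the chair with the chain axial, carries mainly 2S and is removed in step 4).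

**Step 3**
Reactants: 6 methyl 3-oxopentanoate; 7 2-(trimethylsilyl)ethanol
Product: 8 2-(trimethylsilyl)ethyl 3-oxopentanoate
Conditions: DMAP (0.3 equiv), toluene, reflux, 4 Å MS (MeOH removal), 16 h
Reagents that add atoms: none
Why: The same acylketene-type DMAP transesterification of a β-keto ester is driven by removal of methanol and is routine with a primary alcohol.

**Step 4**
Reactants: 5 (2R,4E,8E)-2-acetyl-2,5,9,13-tetramethyltetradeca-4,8,12-trienoic acid; 8 2-(trimethylsilyl)ethyl 3-oxopentanoate
Product: 12 2-(trimethylsilyl)ethyl (3R)-6-hydroxy-2,3,5-trimethyl-4-oxo-3-[(2E,6E)-3,7,11-trimethyldodeca-2,6,10-trienyl]cyclohexa-1,5-diene-1-carboxylate, via acyl imidazolide of 5 9 (not isolated), via dilithio dianion of 8 10 (not isolated), via open-chain triketo ester 11 (not isolated)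
Conditions: 5, CDI (1.0 equiv), THF, 0 °C to rt, 1 h; cannulated into 10 [8 (3.3 equiv), LDA (6.6 equiv), THF, −78 to 0 °C] at −78 °C, then to −20 °C, 2 h; AcOH (6.6 equiv), then rt to 40 °C, 12 h in the resulting i-Pr2NH/imidazole/LiOAc buffer; chromatography on AgNO3–SiO2 removes the 2'Z isomer
Reagents that add atoms: 1,1'-carbonyldiimidazole (CDI), O=C(n1ccnc1)n1ccnc1 (imidazolyl group of 9 only, lost again before 12); lithium diisopropylamide (LDA), CC(C)[N-]C(C)C.[Li+] (Li of 10 only)
Why: The acyl imidazolide is a better acceptor than the pinacolone-like methyl ketone, so the Huckin–Weiler dianion is acylated at its γ-carbon, and in the amine buffer the most acidic CH2 of 11 closes onto the acetyl C=O in a biomimetic intramolecular Knoevenagel aldol condensation (the competing Claisen mode is blocked by the quaternary carbon) to give the stabilised vinylogous acid, while the non-enolisable stereocentre is untouched.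

**Step 5**
Reactants: 12 TMSE ester of the target
Product: 13 (3R)-6-hydroxy-2,3,5-trimethyl-4-oxo-3-[(2E,6E)-3,7,11-trimethyldodeca-2,6,10-trienyl]cyclohexa-1,5-diene-1-carboxylic acid (target, CID137333727)
Conditions: TBAF (4 equiv), THF, 0 °C to rt, 3 h; ice-cold 0.5 M HCl/EtOAc; concentrated below 20 °C
Reagents that add atoms: none
Why: Fluoride attacks silicon and the β-silylethyl ester fragments to ethene, Me3SiF and the carboxylate without acid or acyl attack, so the acid-sensitive triene and the quaternary centre (no α-H, no [3,3] reversal at this temperature) survive, and cold acidification avoids decarboxylation.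

**Compound list**
1 | (+)-(3S,6E)-nerolidol, (3S,6E)-3,7,11-trimethyldodeca-1,6,10-trien-3-ol | C=C[C@@](C)(O)CC/C=C(\C)CCC=C(C)C | starting material
2 | ethyl 2-methyl-3-oxobutanoate (racemic) | CCOC(=O)C(C)C(C)=O | starting material
3 | (3S,6E)-nerolidyl 2-methyl-3-oxobutanoate | C=C[C@@](C)(OC(=O)C(C)C(C)=O)CC/C=C(\C)CCC=C(C)C | intermediate
4 | dilithium dienediolate of 3 (ester O-alkyl trans to the C(OLi)=CH2 group) | C=C[C@@](C)(O/C([O-])=C(C)/C([O-])=C)CC/C=C(\C)CCC=C(C)C.[Li+].[Li+] | intermediate
5 | (2R,4E,8E)-2-acetyl-2,5,9,13-tetramethyltetradeca-4,8,12-trienoic acid | CC(C)=CCC/C(C)=C/CC/C(C)=C/C[C@@](C(C)=O)(C)C(=O)O | intermediate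
6 | methyl 3-oxopentanoate | CCC(=O)CC(=O)OC | starting material
7 | 2-(trimethylsilyl)ethanol | C[Si](C)(C)CCO | starting material
8 | 2-(trimethylsilyl)ethyl 3-oxopentanoate | CCC(=O)CC(=O)OCC[Si](C)(C)C | intermediate
9 | (2R,4E,8E)-2-acetyl-1-(imidazol-1-yl)-2,5,9,13-tetramethyltetradeca-4,8,12-trien-1-one | CC(C)=CCC/C(C)=C/CC/C(C)=C/C[C@@](C(C)=O)(C)C(=O)n1ccnc1 | intermediate
10 | dilithio α,γ-dianion of 8 | CC=C([O-])C=C([O-])OCC[Si](C)(C)C.[Li+].[Li+] | intermediate
11 | 2-(trimethylsilyl)ethyl (6R,8E,12E)-6-acetyl-4,6,9,13,17-pentamethyl-3,5-dioxooctadeca-8,12,16-trienoate (labile C4 epimers) | CC(C)=CCC/C(C)=C/CC/C(C)=C/C[C@@](C(C)=O)(C)C(=O)C(C)C(=O)CC(=O)OCC[Si](C)(C)C | intermediate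
12 | 2-(trimethylsilyl)ethyl (3R)-6-hydroxy-2,3,5-trimethyl-4-oxo-3-[(2E,6E)-farnesyl]cyclohexa-1,5-diene-1-carboxylate | CC(C)=CCC/C(C)=C/CC/C(C)=C/C[C@@]1(C)C(=O)C(C)=C(O)C(C(=O)OCC[Si](C)(C)C)=C1C | intermediate
13 | (3R)-6-hydroxy-2,3,5-trimethyl-4-oxo-3-[(2E,6E)-farnesyl]cyclohexa-1,5-diene-1-carboxylic acid | CC(C)=CCC/C(C)=C/CC/C(C)=C/C[C@@]1(C)C(=O)C(C)=C(O)C(C(=O)O)=C1C | target

**Step count**
Total steps: 5. Longest linear sequence: 4 (steps 1, 2, 4, 5, starting from 1).

**Steps most likely to fail**

Step 2 is the riskiest.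
- The methyl group and the CH2R chain on the carbinol carbon differ little in size, so I expect only about 2–3:1 E:Z (an estimate, not a measured value).
- The ee of the E isomer depends on the chelated enolate geometry and on the chair preference holding.
- Free acid 5 decarboxylates within hours at room temperature.

The fallback sets out from 3 and comes back at 5. Dianion 4 is generated as before but trapped at −78 °C with Me3SiCl. This gives the neutral ketene acetal (3S,6E)-nerolidyl 1,3-bis(trimethylsilyloxy)-2-methylbuta-1,3-dien-1-yl ether F1, which is freed from salts and amine and checked for geometry by NOE. It then undergoes an Ireland–Claisen rearrangement in toluene at 0–25 °C. The product is trimethylsilyl (2R,4E,8E)-2,5,9,13-tetramethyl-2-[1-(trimethylsilyloxy)ethenyl]tetradeca-4,8,12-trienoate F2. Acid and ketone are both masked in it, so nothing can decarboxylate on storage. Cold aqueous citric acid in THF releases 5 just before use.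

Step 4 is next.
- The basic dianion may enolise or add to the methyl ketone of 9.
- The α-quaternary acyl group is hindered.
- The 2,2-disubstituted 1,3-dicarbonyl unit can undergo retro-Claisen cleavage in strong base.

The fallback sets out from 5 and 8 and comes back at 11, and it avoids strong base in the C–C bond formation. Acid 5 is treated with 1-chloro-N,N,2-trimethylprop-1-en-1-amine in CH2Cl2 at 0 °C to give (2R,4E,8E)-2-acetyl-2,5,9,13-tetramethyltetradeca-4,8,12-trienoyl chloride F3. Separately, 8 is silylated with Me3SiCl/Et3N to 2-(trimethylsilyl)ethyl 3-(trimethylsilyloxy)pent-2-enoate F4. LDA/Me3SiCl at −78 °C then gives 1,3-bis(trimethylsilyloxy)-1-[2-(trimethylsilyl)ethoxy]penta-1,3-diene F5. Mixing F3 and F5 in CH2Cl2 from −78 to 20 °C without Lewis acid (Chan-type γ-acylation of a bis-silyl dienol ether) gives the 3-O-trimethylsilyl enol ether of the triketo ester F6. Aqueous NaHCO3 work-up hydrolyses it to 11, which is cyclised with Et3N in CH2Cl2 to 12.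

Step 1 is the third. An α-substituted ethyl β-keto ester forms its acylketene slowly, and forcing the temperature would start the Carroll reaction with decarboxylation. The fallback sets out from 1 and comes back at 3. Nerolidol is heated briefly (xylene, 130 °C, 40 min) with commercial 2,2,6-trimethyl-4H-1,3-dioxin-4-one. Retro-[4+2] of the dioxinone releases acetylketene, which acylates the alcohol to (3S,6E)-nerolidyl 3-oxobutanoate F7. Mono-C-methylation with MeI (1.05 equiv) and K2CO3 in acetone at rt then gives 3.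

**Further compounds**
F1 | step 2 | (3S,6E)-nerolidyl 1,3-bis(trimethylsilyloxy)-2-methylbuta-1,3-dien-1-yl ether | C=C[C@@](C)(O/C(O[Si](C)(C)C)=C(C)/C(=C)O[Si](C)(C)C)CC/C=C(\C)CCC=C(C)C
F2 | step 2 | trimethylsilyl (2R,4E,8E)-2,5,9,13-tetramethyl-2-[1-(trimethylsilyloxy)ethenyl]tetradeca-4,8,12-trienoate | CC(C)=CCC/C(C)=C/CC/C(C)=C/C[C@@](C(=C)O[Si](C)(C)C)(C)C(=O)O[Si](C)(C)C
F3 | step 4 | (2R,4E,8E)-2-acetyl-2,5,9,13-tetramethyltetradeca-4,8,12-trienoyl chloride | CC(C)=CCC/C(C)=C/CC/C(C)=C/C[C@@](C(C)=O)(C)C(=O)Cl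
F4 | step 4 | 2-(trimethylsilyl)ethyl 3-(trimethylsilyloxy)pent-2-enoate | CCC(O[Si](C)(C)C)=CC(=O)OCC[Si](C)(C)C
F5 | step 4 | 1,3-bis(trimethylsilyloxy)-1-[2-(trimethylsilyl)ethoxy]penta-1,3-diene | CC=C(O[Si](C)(C)C)C=C(O[Si](C)(C)C)OCC[Si](C)(C)C
F6 | step 4 | 3-O-trimethylsilyl enol ether of triketo ester 11 | CC(C)=CCC/C(C)=C/CC/C(C)=C/C[C@@](C(C)=O)(C)C(=O)C(C)C(O[Si](C)(C)C)=CC(=O)OCC[Si](C)(C)C
F7 | step 1 | (3S,6E)-nerolidyl 3-oxobutanoate | C=C[C@@](C)(OC(=O)CC(C)=O)CC/C=C(\C)CCC=C(C)C
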